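**Assumption:** the target has no stereocentre, so "single enantiomer" is read as the achiral compound itself and no stereocontrol is needed.

## Retrosynthetic overview

1. The target is the hydrolytically opened form of 8-hydroxy-6-methoxy-3-undecylisocoumarin; aqueous base converts the lactone into the open keto acid.
2. Key disconnection: the aryl C6–CH2 bond. 4-Methoxysalicylic acid supplies the aryl carbon as a carboxylate-directed aryl–Rh(III) nucleophile. The ketone α-carbon is used as an acceptor (an α-oxo Rh-carbene from a β-keto sulfoxonium ylide, i.e. an enolonium equivalent) instead of as an enolate.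
3. The ylide comes from lauroyl chloride and dimethylsulfoxonium methylide, which supplies the future benzylic carbon.
4. Rings: the benzene ring is bought. The only ring formed is the pyranone of the isocoumarin, which closes after the C–C bond is made and is reopened in the same flask.

## Route

Step 1
Reactants: 1 dodecanoyl chloride (lauroyl chloride); 2 trimethylsulfoxonium iodide
Product: 4 1-[dimethyl(oxo)-λ6-sulfanylidene]tridecan-2-one, via dimethylsulfoxonium methylide 3 (not isolated)
Conditions: 2 (3.0 equiv), KOtBu (3.0 equiv), THF, reflux, 2 h; then 1 (1.0 equiv), 0 °C to rt, 2 h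
Reagents that add atoms: none
Why: The Corey–Chaykovsky ylide 3 is C-acylated by the acid chloride and a second equivalent of 3 deprotonates the acylsulfoxonium salt, giving the stable β-keto sulfoxonium ylide (acylation of a sulfur ylide); no stereocentre is formed.

Step 2
Reactants: 4 1-[dimethyl(oxo)-λ6-sulfanylidene]tridecan-2-one; 5 2-hydroxy-4-methoxybenzoic acid (4-methoxysalicylic acid)
Product: 7 2-hydroxy-4-methoxy-6-(2-oxotridecyl)benzoic acid, via 8-hydroxy-6-methoxy-3-undecyl-1H-isochromen-1-one 6 (not isolated)
Conditions: 5 (1.0 equiv), 4 (1.5 equiv), [Cp*RhCl2]2 (4 mol %), AgSbF6 (16 mol %), NaOAc (30 mol %), HFIP, 80 °C (sealed tube), 16 h; evaporate; then KOH (6 equiv), EtOH/H2O 3:1, 70 °C, 2 h (same flask); then 1 M HCl to pH 2–3, 0 °C, extract, crystallise (hexane/EtOAc)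
Reagents that add atoms: water (delivered as aqueous KOH), O
Why: Carboxylate-directed Cp*Rh(III) C–H activation can occur only at C6, the single free position ortho to CO2H; the rhodacycle binds the ylide, loses DMSO to give an α-oxo Rh-carbene (the ketone α-carbon now an acceptor), and migratory insertion plus protodemetalation installs the 2-oxotridecyl chain (Rh(III)-catalysed C–H acylmethylation/annulation with a sulfoxonium ylide, known for benzoic acids but untested on a free salicylic acid); whatever lactonises to isocoumarin 6 in the acidic medium is reopened by hydroxide (enol-lactone saponification), so lactone and open form converge on 7; no stereocentre is formed.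

## Compound list

1 | dodecanoyl chloride | CCCCCCCCCCCC(=O)Cl | starting material
2 | trimethylsulfoxonium iodide | C[S+](C)(C)=O.[I-] | starting material
3 | dimethylsulfoxonium methylide | C=S(C)(C)=O | intermediate
4 | 1-[dimethyl(oxo)-λ6-sulfanylidene]tridecan-2-one | CCCCCCCCCCCC(=O)C=S(C)(C)=O | intermediate
5 | 2-hydroxy-4-methoxybenzoic acid | COc1ccc(C(=O)O)c(O)c1 | starting material
6 | 8-hydroxy-6-methoxy-3-undecyl-1H-isochromen-1-one | CCCCCCCCCCCC1=Cc2cc(OC)cc(O)c2C(=O)O1 | intermediate
7 | 2-hydroxy-4-methoxy-6-(2-oxotridecyl)benzoic acid | CCCCCCCCCCCC(=O)Cc1cc(OC)cc(O)c1C(=O)O | target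

## Summary

Total step count: 2 (step 2 is one pot, two stages).
Longest linear sequence: 2 (1 → 4 → 7).

The route has only two steps, so the three weakest points are ranked as follows.

**1. Step 2, C–H stage.** The free salicylic acid may bind Rh as an O,O-chelate, or its acidity may protonate and destroy the ylide before C–H activation. The fallback sets out from 5 and comes back at 7. Compound 5 is acetylated (Ac2O, cat. H2SO4, 60 °C) to 2-acetoxy-4-methoxybenzoic acid F1, which can no longer chelate. F1 is coupled with 4 under the same Rh conditions to give 6-methoxy-1-oxo-3-undecyl-1H-isochromen-8-yl acetate F2. The KOH stage then removes the acetate and opens the lactone in one operation, delivering 7.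

**2. Step 2, release stage.** The open keto acid may relactonise or be hard to separate from residual acid 5 after acidification. The fallback sets out from 6 and comes back at 7. After the Rh stage, 6 is isolated as a neutral compound (NaHCO3 wash, chromatography). It is opened by alcoholysis with benzyl alcohol (10 equiv) and TBD (1.2 equiv) in THF at 40 °C to give benzyl 2-hydroxy-4-methoxy-6-(2-oxotridecyl)benzoate F3, which is purified on silica. Hydrogenolysis (H2, 1 atm, Pd/C, EtOAc, rt) then releases 7 without acid or water; the aliphatic ketone is untouched.

**3. Step 1.** The enolisable acid chloride may give the ketene and its dimers with the basic ylide. The fallback sets out from 1 and comes back at 4. Compound 1 is converted with 4-nitrophenol and Et3N in CH2Cl2 into 4-nitrophenyl dodecanoate F4, an acyl donor that does not form a ketene under these conditions. F4 is then treated with ylide 3 (from 2 and excess KOtBu, THF, rt) to give 4.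

## Further compounds

F1 | step 2 | 2-acetoxy-4-methoxybenzoic acid | COc1ccc(C(=O)O)c(OC(C)=O)c1
F2 | step 2 | 6-methoxy-1-oxo-3-undecyl-1H-isochromen-8-yl acetate | CCCCCCCCCCCC1=Cc2cc(OC)cc(OC(C)=O)c2C(=O)O1
F3 | step 2 | benzyl 2-hydroxy-4-methoxy-6-(2-oxotridecyl)benzoate | CCCCCCCCCCCC(=O)Cc1cc(OC)cc(O)c1C(=O)OCc1ccccc1
F4 | step 1 | 4-nitrophenyl dodecanoate | CCCCCCCCCCCC(=O)Oc1ccc(cc1)[N+](=O)[O-]
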